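## Analysis of the target

Premarineosin A (22) is a [9](2,5)pyrrolophane. Its twelve-membered ansa ring consists of ring C (a 2,5-disubstituted pyrrole), the methine Ca on pyrrole C2, the branch carbon Cb and seven CH2 groups that lead back to pyrrole C5. Ca and Cb are also ring atoms of a tetrahydropyran (O, CMe, CH2, Cb, Ca, Cspiro). Cspiro is an N,O-ketal carbon and at the same time C5 of ring B, a 3-methoxy-2H-pyrrole that carries ring A (pyrrol-2-yl) on its C=N carbon.

All four stereocentres lie on the tetrahydropyran: CMe (S), Cb (S), Ca (S) and Cspiro (R). Methyl and bridge are trans across the ring, the bridge on Cb and ring C on Ca are trans, and ring C is cis to the ring B nitrogen.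

Two features invite the strategy. Without the O–Cspiro bond, rings A and B are a 4-methoxy-2,2'-bipyrrole and Ca is the meso carbon of a dipyrromethane; the target is therefore the internal alcohol adduct of a two-electron-oxidised, dearomatised dipyrromethane. Secondly, the five atoms O–CMe(CH3)–CH2–Cb–Ca are those of γ-valerolactone.

Sensitive groups are the N,O-ketal (acid ionises it to a cation that can tautomerise to a prodiginine chromophore), the methoxy enol ether within a 1-azadiene, three electron-rich pyrrole units, and the doubly activated Ca–H. The difficulty is a quaternary spiro ketal next to a tertiary stereocentre inside a strained ansa ring, at an oxidation level between pyrrole and pyrrolinone.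

## Retrosynthetic reasoning

**22 to 21 (cut O–Cspiro).** Removing this bond and adding two hydrogens re-aromatises ring B and gives the leuco compound 21, in which only Ca, Cb and CMe are stereogenic. Forward, a mild oxidant must take two electrons from the methoxybipyrrole, and the tethered (S)-alcohol must capture C5 of ring B before the Ca proton is lost. This one event makes the tetrahydropyran, the spiro centre and the 2H-pyrrole.

**21 to 15 and 20 (cut Ca–C5 of ring B).** This is the bond a dipyrromethane synthesis makes: an α-free, electron-rich pyrrole (20) adds to the cation obtained by ionising a 2-pyrrolylcarbinol derivative. In 15 the carbinol oxygen is the same oxygen that later becomes the ketal oxygen, tied up as a tetrahydrofuran. Ionisation therefore releases the alcohol exactly when the cation forms, and no protecting group is needed. The cut is made here, and not at the ring A–ring B bond, because it lets the whole bipyrrole enter as one stable, separately made piece and puts the oxidation last.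

**15 to 13 (cut a C–C bond in the middle of the bridge, through 14).** Ring-closing olefin metathesis followed by hydrogenation closes the ansa ring at a site far from the pyrrole and from the acid-labile ether. The pyrrole must be N–H at this stage so that the bridge can pass across nitrogen.

**13 to 11 to 8 and 4 (cut Ca–C2 of ring C).** A 5-metalated N-Boc pyrrole adds to the lactol 4. The carbinol centre formed needs no control because it is ionised later. Working at the lactol (aldehyde) level means Cb is never α to a ketone.

**4 to 3 to 1 and 2.** The lactol comes from the trans-allylated lactone 3, and this from (S)-γ-valerolactone (1) and allyl bromide (2). The bought CMe centre sets Cb by 1,3-induction in the enolate alkylation.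

**Side pieces.** 8 comes from 5 and 6 by hydroboration and sp3–sp2 cross-coupling. 20 comes from 19, and this from lactam 16 and boronic acid 17 through the lactam-derived triflate 18.

## Alternatives that were turned down

Alternative 1: the textbook route. The ring A–ring B bond is cut last (spiro-lactam A1, then imidoyl triflate, then coupling with 17). A1 is made from the hydroxy keto amide A2 by acid-mediated N-acyliminium ketalisation, and the ansa ring by metathesis. It was turned down for four reasons. In A2, Ca is flanked by a ketone and a pyrrole and is therefore very prone to epimerisation. A2 needs a linear build-up of a 3-methoxy-4-oxo-enamide. Every stereocentre must be set separately. Ring A arrives only through a moisture-sensitive triflate next to an acid-labile ketal. The step count would be roughly twice that of the route below.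

Alternative 2: an intramolecular inverse-demand hetero-Diels–Alder reaction of the enone prodiginine A3. The enone would act as the oxadiene and the exocyclic Ca=C5 bond of ring B as the dienophile, giving dihydropyran A4 with the ansa ring, Ca, Cb and Cspiro in one step. It was turned down because the polarity is mismatched. The oxadiene needs the nucleophilic terminus of the dienophile at Ca, but ring C as π-donor makes C5 of ring B the nucleophilic end and Ca the electrophilic meso carbon. The matched orientation would thus join O to Ca. In addition the cycloaddition must close a twelve-membered ring. A4 would also need a chemoselective, face-selective hydrogenation of its cyclic enol ether in the presence of the more easily reduced methoxy-azadiene, with CMe set last.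

Alternative 3: a biomimetic oxidative carbocyclisation of the open-chain (S)-23-hydroxyundecylprodiginine A5. A radical at Cb would add to the meso carbon Ca, followed by oxidation and capture by the hydroxyl. It was turned down because no chemical reagent can pick the Cb methylene out of eight similar ones. A pre-installed radical precursor at Cb would have to be built with the chain anyway. The macrocyclising radical addition competes with reduction and with attack at other positions of the chromophore. Finally, Cb (a planar radical) and Ca would be formed without any controlling element, the only stereocentre being the remote CMe.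

Key step: step 9

Assumption: compounds 1, 6, 16 and 17 are taken as commercial; the configuration at Ca in 11–15 is left uncontrolled on purpose, since this centre is ionised in step 9. Bridge numbering used in names: C1 = Ca (on pyrrole C2), C2 = Cb, C3–C9 = the seven CH2 groups (C9 on pyrrole C5).

## Route

Step 1
Reactants: 1 (S)-γ-valerolactone; 2 allyl bromide
Product: 3 (3S,5S)-5-methyl-3-(prop-2-en-1-yl)oxolan-2-one
Conditions: LDA (lithium diisopropylamide), THF, –78 °C; then 2, –78 → –40 °C
Reagents that add atoms: none
Why: Alkylation of the lithium enolate of a γ-substituted butyrolactone; the electrophile should enter anti to the γ-methyl group (1,3-induction), which gives the trans lactone and sets Cb, and the minor cis isomer is removed by chromatography.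

Step 2
Reactants: 3 (3S,5S)-5-methyl-3-(prop-2-en-1-yl)oxolan-2-one
Product: 4 (3S,5S)-5-methyl-3-(prop-2-en-1-yl)oxolan-2-ol (anomers)
Conditions: i-Bu2AlH (1.1 equiv), CH2Cl2, –78 °C; aqueous Rochelle salt
Reagents that add atoms: none
Why: Half-reduction of a γ-lactone at low temperature stops at the aluminium lactolate; the alkene and both stereocentres are untouched, and Cb never becomes α to a ketone.

Step 3
Reactants: 5 hexa-1,5-diene; 6 tert-butyl 2-bromo-1H-pyrrole-1-carboxylate
Product: 8 tert-butyl 2-(hex-5-en-1-yl)-1H-pyrrole-1-carboxylate, via hexenylborane 7 (not isolated)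
Conditions: 9-BBN, 5 (4 equiv), THF, 0 °C → rt; then 6, Pd(dppf)Cl2 (3 mol %), K3PO4 (aq), DMF, 50 °C
Reagents that add atoms: none
Why: Hydroboration of one terminus of the diene (used in excess) and B-alkyl Suzuki–Miyaura coupling with the 2-bromopyrrole; phosphate base at 50 °C should leave the N-Boc group in place.

Step 4
Reactants: 8 tert-butyl 2-(hex-5-en-1-yl)-1H-pyrrole-1-carboxylate; 4 (3S,5S)-5-methyl-3-(prop-2-en-1-yl)oxolan-2-ol
Product: 11 tert-butyl 2-[(2S,4S)-1,4-dihydroxy-2-(prop-2-en-1-yl)pentyl]-5-(hex-5-en-1-yl)-1H-pyrrole-1-carboxylate (C1 epimers), via lithiopyrrole 9 (not isolated), via pyrrolylmagnesium bromide 10 (not isolated)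
Conditions: lithium 2,2,6,6-tetramethylpiperidide, THF, –78 °C; MgBr2·OEt2; then 4 (0.45 equiv), –78 → 0 °C; aq NH4Cl
Reagents that add atoms: none
Why: Carbamate-directed α-lithiation at the free C5 of the pyrrole, transmetalation to the more stable magnesium species, and 1,2-addition to the open aldehyde form of the lactolate (one equivalent is spent on the O–H). The new carbinol centre Ca forms without control, which does not matter; any Boc that shifts from N to O converges in step 5.

Step 5
Reactants: 11 tert-butyl 2-[(2S,4S)-1,4-dihydroxy-2-(prop-2-en-1-yl)pentyl]-5-(hex-5-en-1-yl)-1H-pyrrole-1-carboxylate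
Product: 13 2-(hex-5-en-1-yl)-5-[(3S,5S)-5-methyl-3-(prop-2-en-1-yl)oxolan-2-yl]-1H-pyrrole (epimers at oxolane C2), via pyrrolyl diol 12 (not isolated)
Conditions: NaOMe (0.3 equiv), MeOH–THF, 0 °C → rt; then PPTS (5 mol %), 4 Å MS, CH2Cl2, 0 °C
Reagents that add atoms: none
Why: Methoxide cleaves the activated N-acylpyrrole carbamate, and mild acid ionises the N–H pyrrolylcarbinol to its azafulvenium ion, which the γ-hydroxyl traps in a 5-exo closure (SN1 substitution of a 2-pyrrolylcarbinol). Both α-positions of the pyrrole are blocked, so self-condensation is suppressed. The ether masks carbinol and alcohol at once, and the free N–H is needed so that the bridge can later pass across nitrogen.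

Step 6
Reactants: 13 2-(hex-5-en-1-yl)-5-[(3S,5S)-5-methyl-3-(prop-2-en-1-yl)oxolan-2-yl]-1H-pyrrole
Product: 15 tetrahydrofuran-fused [9](2,5)pyrrolophane (O–CH(CH3)–CH2 unit joining bridge C1 through O to bridge C2; C2 S; methyl carbinol carbon S; C1 epimers), via macrocyclic alkene 14 (not isolated)
Conditions: second-generation Grubbs catalyst (7 mol %), toluene (1 mM), 60 °C; then H2 (7 atm), 70 °C
Reagents that add atoms: none
Why: Ring-closing olefin metathesis forms the twelve-membered ansa ring at a bond remote from pyrrole and ether, and the ruthenium residue serves as hydrogenation catalyst under H2 (tandem metathesis–hydrogenation), so the E/Z mixture converges to one saturated bridge. The neutral conditions spare the acid-labile ether.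

Step 7
Reactants: 16 4-methoxy-1,5-dihydro-2H-pyrrol-2-one; 17 [1-(tert-butoxycarbonyl)-1H-pyrrol-2-yl]boronic acid
Product: 19 tert-butyl 4'-methoxy-1H,1'H-[2,2'-bipyrrole]-1-carboxylate, via imidoyl triflate 18 (not isolated)
Conditions: Tf2O, CH2Cl2, 0 °C; then 17, Pd(PPh3)4 (5 mol %), K2CO3 (aq), 1,4-dioxane, 85 °C
Reagents that add atoms: none
Why: O-Sulfonylation of the vinylogous lactam gives an imidoyl triflate that undergoes Suzuki–Miyaura coupling with the pyrrol-2-ylboronic acid, the established lactam-triflate way to the bipyrrole of prodiginines. The coupled 2H-pyrrole tautomerises to the aromatic bipyrrole.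

Step 8
Reactants: 19 tert-butyl 4'-methoxy-1H,1'H-[2,2'-bipyrrole]-1-carboxylate
Product: 20 4-methoxy-1H,1'H-2,2'-bipyrrole
Conditions: NaOMe (0.5 equiv), MeOH–THF, rt, argon; used at once
Reagents that add atoms: none
Why: Methanolysis of the N-acylpyrrole-type carbamate frees the air-sensitive bipyrrole just before it is needed.

Step 9
Reactants: 15 tetrahydrofuran-fused [9](2,5)pyrrolophane; 20 4-methoxy-1H,1'H-2,2'-bipyrrole
Product: 22 premarineosin A, via leuco adduct 21 (not isolated)
Conditions: 20 (1.2 equiv), camphorsulfonic acid (5 mol %), CH2Cl2, –40 → 0 °C, argon; then NaHCO3, activated MnO2 (10 equiv), 0 °C → rt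
Reagents that add atoms: none
Why: Proposed new method: catalytic acid ionises the Ca–O bond of 15 to the ring C azafulvenium ion, which frees the (S)-alcohol, and C5 of 20 (the α-position next to OMe, its most nucleophilic site) adds as in a dipyrromethane synthesis (Friedel–Crafts) to give 21. Ca is set in this addition by peripheral attack: the bridge crosses one face of the cation above N–H, so 20 should enter from the outer face, which is also the face of the hydroxypropyl arm, and this places H on Ca anti to H on Cb as in 22. MnO2 then takes two electrons and the ring B N–H proton from the most electron-rich π-system, the 5-alkyl-4-methoxy-2,2'-bipyrrole, to give a delocalised cation (2H-pyrrolium on ring B, azafulvenium on ring A) that is electrophilic at C5 of ring B, and the tethered hydroxyl captures it. This closes the tetrahydropyran in a 6-exo-trig mode (O on C5 of ring B) and creates the spiro N,O-ketal and the 2H-pyrrole in the same event; the closest known reaction types are the oxidative dearomatising spiroketalisation of hydroxyalkyl phenols with PhI(OAc)2 and the oxidation of dipyrromethanes to dipyrrins, which passes through the same kind of cation. Cspiro is controlled by a chair transition state with the Ca and Cb ring substituents equatorial, in which the small ring B nitrogen takes the axial site (anomeric stabilisation, hydrogen bond to N–H of ring C) and the bulkier C(OMe)= arm the equatorial one; as the ketal can reopen to the same cation, this centre can also settle thermodynamically. The selectivity needed is capture by oxygen at C5 instead of loss of the Ca proton, which would give the conjugated macrocyclic prodiginine; it is secured by the unimolecular six-membered closure, by the faster N–H than C–H deprotonation of the radical cation, and by the A(1,3) strain between the Cb branch and the ring B methoxy group that opposes planarisation at Ca.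

## Compound list

1 | (S)-γ-valerolactone, (5S)-5-methyloxolan-2-one | C[C@H]1CCC(=O)O1 | starting material
2 | allyl bromide (3-bromoprop-1-ene) | C=CCBr | starting material
3 | (3S,5S)-5-methyl-3-(prop-2-en-1-yl)oxolan-2-one (trans) | C[C@H]1C[C@H](CC=C)C(=O)O1 | intermediate
4 | (3S,5S)-5-methyl-3-(prop-2-en-1-yl)oxolan-2-ol (anomers) | C[C@H]1C[C@H](CC=C)C(O)O1 | intermediate
5 | hexa-1,5-diene | C=CCCC=C | starting material
6 | tert-butyl 2-bromo-1H-pyrrole-1-carboxylate | CC(C)(C)OC(=O)n1cccc1Br | starting material
7 | 9-(hex-5-en-1-yl)-9-borabicyclo[3.3.1]nonane | C=CCCCCB1C2CCCC1CCC2 | intermediate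
8 | tert-butyl 2-(hex-5-en-1-yl)-1H-pyrrole-1-carboxylate | CC(C)(C)OC(=O)n1cccc1CCCCC=C | intermediate
9 | tert-butyl 2-(hex-5-en-1-yl)-5-lithio-1H-pyrrole-1-carboxylate | CC(C)(C)OC(=O)n1c([Li])ccc1CCCCC=C | intermediate
10 | [1-(tert-butoxycarbonyl)-5-(hex-5-en-1-yl)-1H-pyrrol-2-yl]magnesium bromide | CC(C)(C)OC(=O)n1c([Mg]Br)ccc1CCCCC=C | intermediate
11 | tert-butyl 2-[(2S,4S)-1,4-dihydroxy-2-(prop-2-en-1-yl)pentyl]-5-(hex-5-en-1-yl)-1H-pyrrole-1-carboxylate (C1 epimers) | C[C@H](O)C[C@H](CC=C)C(O)c1ccc(CCCCC=C)n1C(=O)OC(C)(C)C | intermediate
12 | (2S,4S)-1-[5-(hex-5-en-1-yl)-1H-pyrrol-2-yl]-2-(prop-2-en-1-yl)pentane-1,4-diol (C1 epimers) | C[C@H](O)C[C@H](CC=C)C(O)c1ccc(CCCCC=C)[nH]1 | intermediate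
13 | 2-(hex-5-en-1-yl)-5-[(3S,5S)-5-methyl-3-(prop-2-en-1-yl)oxolan-2-yl]-1H-pyrrole (epimers at oxolane C2) | C[C@H]1C[C@H](CC=C)C(O1)c1ccc(CCCCC=C)[nH]1 | intermediate
14 | macrocyclic alkene: [9](2,5)pyrrolophane with a C4=C5 double bond in the bridge (E/Z), bridge C1 and C2 fused to the (5S)-5-methyloxolane (O on C1), C2 S, C1 epimers | C[C@H]1C[C@@H]2CC=CCCCCc3ccc([nH]3)C2O1 | intermediate
15 | tetrahydrofuran-fused [9](2,5)pyrrolophane: saturated bridge, O–CH(CH3)–CH2 unit joining bridge C1 (through O) to bridge C2, C2 S, methyl carbinol carbon S, C1 epimers | C[C@H]1C[C@@H]2CCCCCCCc3ccc([nH]3)C2O1 | intermediate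
16 | 4-methoxy-1,5-dihydro-2H-pyrrol-2-one (4-methoxy-3-pyrrolin-2-one) | COC1=CC(=O)NC1 | starting material
17 | [1-(tert-butoxycarbonyl)-1H-pyrrol-2-yl]boronic acid | CC(C)(C)OC(=O)n1cccc1B(O)O | starting material
18 | 3-methoxy-2H-pyrrol-5-yl trifluoromethanesulfonate | COC1=CC(OS(=O)(=O)C(F)(F)F)=NC1 | intermediate
19 | tert-butyl 4'-methoxy-1H,1'H-[2,2'-bipyrrole]-1-carboxylate | COc1c[nH]c(-c2cccn2C(=O)OC(C)(C)C)c1 | intermediate
20 | 4-methoxy-1H,1'H-2,2'-bipyrrole | COc1c[nH]c(-c2ccc[nH]2)c1 | intermediate
21 | leuco adduct: [9](2,5)pyrrolophane with the 4-methoxy-1H,1'H-2,2'-bipyrrol-5-yl group on bridge C1 (S) and the (2S)-2-hydroxypropyl group on bridge C2 (S) | C[C@H](O)C[C@@H]1CCCCCCCc2ccc([nH]2)[C@H]1c1[nH]c(-c2ccc[nH]2)cc1OC | intermediate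
22 | premarineosin A (Cspiro R, CMe S, Cb S, Ca S) | COC1=CC(c2ccc[nH]2)=N[C@]12O[C@@H](C)C[C@@H]1CCCCCCCc3ccc([nH]3)[C@H]12 | target

## Step count and risks

Total step count: 9. Longest linear sequence: 6 steps (1, 2, 4, 5, 6, 9).

**Step 9 (key step, carries the label).** Four processes may go wrong:
- After oxidation, loss of the Ca proton (or direct hydride abstraction at Ca) may outrun capture by oxygen and lead to the conjugated prodiginine chromophore.
- The bipyrrole may add with poor facial selectivity at Ca.
- The acid may fragment the dipyrromethane at the ring C–Ca bond.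
- Reversible deprotonation of the azafulvenium ion at Cb (vinylpyrrole formation) may erode that centre.

Fallback with known chemistry, from 15 back to 22, bringing ring B in at the lactam level. 16 is protected (Boc2O, DMAP) to tert-butyl 4-methoxy-2-oxo-2,5-dihydro-1H-pyrrole-1-carboxylate F1 and silylated (TBSOTf, Et3N) to the silyloxypyrrole F2. A BF3·OEt2-mediated vinylogous Mukaiyama-type substitution of 15 with F2 gives the 5-alkylated lactam F3. Aerobic hydroxylation of its dienolate (KOt-Bu, O2, P(OEt)3) gives the hydroxy lactam F4. Trifluoroacetic acid converts F4 through its N-acyliminium ion into the spiro N,O-ketal lactam F5 with loss of Boc. Tf2O gives the imidoyl triflate F6, Suzuki–Miyaura coupling with 17 gives N-Boc-premarineosin A F7, and NaOMe in MeOH returns to 22.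

**Step 6.** Strain of the ansa ring may divert the metathesis to oligomers by cross-metathesis, and ruthenium hydride may migrate the allyl double bond before closure, which contracts the ring.

Fallback, from 1 back to 15, closing the ring at the pyrrole C5–CH2 bond instead. Alkylation of 1 (LDA, DMPU, 7-iodohept-1-ene) gives the lactone F8. tert-Butyl 2,5-dibromo-1H-pyrrole-1-carboxylate F9 (from N-Boc-pyrrole and NBS) is monolithiated with n-BuLi and opens F8; NaOMe completes loss of Boc to give the stable bromo ketone F10. Hydroboration of the terminal alkene with 9-BBN and high-dilution intramolecular B-alkyl Suzuki–Miyaura coupling (Pd(dppf)Cl2, K3PO4, DMF–THF–H2O) give the macrocyclic ketone F11. NaBH4 gives the diol F12, and PPTS closes the ether to 15.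

**Step 4.** The metalated N-Boc pyrrole may decompose by migration of Boc from N to carbon before it adds. The lactolate may open too slowly. Enolisation of the open aldehyde form may erode Cb.

Fallback, from 8 back to 13, by electrophilic substitution instead of an organometallic addition. NaOMe in MeOH converts 8 into 2-(hex-5-en-1-yl)-1H-pyrrole F13. Its free α-position is alkylated by the cyclic oxocarbenium ion of lactol 4 under Sc(OTf)3 catalysis (Friedel–Crafts C-alkylation of the C-glycosylation type), which gives 13 directly.

**Step 7.** The unprotected imidoyl triflate may tautomerise to an electron-rich pyrrolyl triflate that oligomerises under the triflic acid formed, and the boronic acid may protodeboronate.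

Fallback, from 16 back to 20: Vilsmeier–Haack-type condensation of 16 with pyrrole (POCl3, then aqueous base), the classical lactam-plus-pyrrole way to 2,2'-bipyrroles. It gives 20 in one operation without a new isolated compound.

## Further compounds

F1 | step 9 | tert-butyl 4-methoxy-2-oxo-2,5-dihydro-1H-pyrrole-1-carboxylate | COC1=CC(=O)N(C1)C(=O)OC(C)(C)C
F2 | step 9 | tert-butyl 2-{[tert-butyl(dimethyl)silyl]oxy}-4-methoxy-1H-pyrrole-1-carboxylate | COc1cc(O[Si](C)(C)C(C)(C)C)n(c1)C(=O)OC(C)(C)C
F3 | step 9 | 5-alkylated lactam: tert-butyl 3-methoxy-5-oxo-2,5-dihydro-1H-pyrrole-1-carboxylate carrying at C2 the bridge C1 (R) of the [9](2,5)pyrrolophane with the (2S)-2-hydroxypropyl group on bridge C2 (S) | C[C@H](O)C[C@@H]1CCCCCCCc2ccc([nH]2)[C@H]1C1N(C(=O)OC(C)(C)C)C(=O)C=C1OC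
F4 | step 9 | hydroxy lactam: the 2-hydroxy derivative of F3 (N-acyl hemiaminal) | C[C@H](O)C[C@@H]1CCCCCCCc2ccc([nH]2)[C@H]1C1(O)N(C(=O)OC(C)(C)C)C(=O)C=C1OC
F5 | step 9 | spiro N,O-ketal lactam (ring B as 4-methoxy-3-pyrrolin-2-one, configurations as in 22) | COC1=CC(=O)N[C@]12O[C@@H](C)C[C@@H]1CCCCCCCc3ccc([nH]3)[C@H]12
F6 | step 9 | imidoyl triflate of F5 | COC1=CC(OS(=O)(=O)C(F)(F)F)=N[C@]12O[C@@H](C)C[C@@H]1CCCCCCCc3ccc([nH]3)[C@H]12
F7 | step 9 | N-Boc-premarineosin A (Boc on ring A nitrogen) | COC1=CC(c2cccn2C(=O)OC(C)(C)C)=N[C@]12O[C@@H](C)C[C@@H]1CCCCCCCc3ccc([nH]3)[C@H]12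
F8 | step 6 | (3S,5S)-3-(hept-6-en-1-yl)-5-methyloxolan-2-one | C[C@H]1C[C@H](CCCCCC=C)C(=O)O1
F9 | step 6 | tert-butyl 2,5-dibromo-1H-pyrrole-1-carboxylate | CC(C)(C)OC(=O)n1c(Br)ccc1Br
F10 | step 6 | (2S,4S)-1-(5-bromo-1H-pyrrol-2-yl)-2-(hept-6-en-1-yl)-4-hydroxypentan-1-one | C[C@H](O)C[C@H](CCCCCC=C)C(=O)c1ccc(Br)[nH]1
F11 | step 6 | macrocyclic ketone: [9](2,5)pyrrolophan-1-one with the (2S)-2-hydroxypropyl group on bridge C2 (S) | C[C@H](O)C[C@@H]1CCCCCCCc2ccc([nH]2)C1=O
F12 | step 6 | macrocyclic diol: [9](2,5)pyrrolophan-1-ol with the (2S)-2-hydroxypropyl group on bridge C2 (S), C1 epimers | C[C@H](O)C[C@@H]1CCCCCCCc2ccc([nH]2)C1O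
F13 | step 4 | 2-(hex-5-en-1-yl)-1H-pyrrole | C=CCCCCc1ccc[nH]1
F0 | step 7 | none | none
A1 | alternative 1 | spiro N,O-ketal lactam (ring B as 4-methoxy-3-pyrrolin-2-one) | COC1=CC(=O)N[C@]12O[C@@H](C)C[C@@H]1CCCCCCCc3ccc([nH]3)[C@H]12
A2 | alternative 1 | hydroxy keto amide: (E)-3-methoxy-4-oxobut-2-enamide attached through C4 to bridge C1 (S) of the [9](2,5)pyrrolophane with the (2S)-2-hydroxypropyl group on bridge C2 (S) | C[C@H](O)C[C@@H]1CCCCCCCc2ccc([nH]2)[C@H]1C(=O)/C(OC)=C\C(N)=O
A3 | alternative 2 | enone prodiginine: prodiginine whose ring C carries a (9E)-11-oxododec-9-en-1-yl chain | COC1=CC(c2ccc[nH]2)=N/C1=C\c1ccc(CCCCCCC/C=C/C(C)=O)[nH]1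
A4 | alternative 2 | dihydropyran cycloadduct (6-methyl-4H-pyran in place of the tetrahydropyran of 22) | COC1=CC(c2ccc[nH]2)=N[C@]12OC(C)=C[C@@H]1CCCCCCCc3ccc([nH]3)[C@H]12
A5 | alternative 3 | (S)-23-hydroxyundecylprodiginine | COC1=CC(c2ccc[nH]2)=N/C1=C\c1ccc(CCCCCCCCC[C@H](C)O)[nH]1
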